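The flavone is disconnected through ring B. A (4+2) cycloaddition of trans-1-methoxy-3-(trimethylsilyloxy)buta-1,3-diene to the C2-ethynyl group of a fully oxygenated chromone should forge C1'–C6' and C2'–C3' in one operation; loss of methanol and of the silyl group then leaves ring B aromatic with O4' as the only free hydroxyl. The step exploits the para relationship in ring B between C1' (bonded to C2) and O4', and it sets O4' apart from O3, O5 and O7 for the later prenylation. The precursor is 2-ethynyl-6-methoxy-3,5,7-tris(methoxymethoxy)chromen-4-one, reached from 2-methoxyresorcinol, whose symmetry fixes the ring A pattern.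

Key step: step 10

Remark: the hydroxyl that closes the pyranone ring must lie para to the methoxy group (otherwise the 8-methoxy isomer would form); this is fixed by the mirror symmetry of phenol 7, and O3, O5 and O7 stay as MOM ethers, which carry no acidic proton that could quench the silyloxydiene, until the last step.

Step 1
Reactants: 1 methyl glycolate
Product: 2 methyl 2-(methoxymethoxy)acetate
Conditions: MOMCl, i-Pr2NEt, CH2Cl2, 0 °C → rt
Reagents that add atoms: chloromethyl methyl ether, COCCl
Why: O-alkylation of the primary alcohol with the highly reactive α-chloro ether under a hindered amine base (MOM acetal formation) is routine and should leave the methyl ester untouched.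

Step 2
Reactants: 2 methyl 2-(methoxymethoxy)acetate
Product: 3 N-methoxy-2-(methoxymethoxy)-N-methylacetamide
Conditions: MeNH(OMe)·HCl, i-PrMgCl, THF, −20 → 0 °C
Reagents that add atoms: N,O-dimethylhydroxylamine hydrochloride, CNOC.Cl
Why: Aminolysis of the ester by the chloromagnesium amide of N,O-dimethylhydroxylamine (Weinreb amide formation) should stop at the amide because the magnesium-chelated tetrahedral adduct does not collapse until work-up, and the MOM acetal is inert to the Grignard base.

Step 3
Reactants: 4 2-methoxyresorcinol (2-methoxybenzene-1,3-diol)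
Product: 5 2-methoxy-1,3-bis(methoxymethoxy)benzene
Conditions: NaH, MOMCl, DMF, 0 °C → rt
Reagents that add atoms: chloromethyl methyl ether, COCCl
Why: Double Williamson etherification of the two equivalent, non-chelated phenoxides with the α-chloro ether should go to completion and gives a substrate with a mirror plane through C2 and C5.

Step 4
Reactants: 5 2-methoxy-1,3-bis(methoxymethoxy)benzene
Product: 7 4-methoxy-3,5-bis(methoxymethoxy)phenol, via aryl pinacol boronate 6 (not isolated)
Conditions: [Ir(OMe)(cod)]2 (cat.), 4,4'-di-tert-butyl-2,2'-bipyridine (cat.), B2pin2, THF, 80 °C; then 30% H2O2, aq. NaOH, 0 °C → rt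
Reagents that add atoms: hydrogen peroxide, OO
Why: Iridium-catalysed aromatic C–H borylation is governed by sterics and should select C5, the only ring C–H with no ortho substituent, after which alkaline peroxide oxidises the C–B bond (1,2-shift of the aryl group from boron to oxygen) to place the free hydroxyl para to the methoxy group.

Step 5
Reactants: 7 4-methoxy-3,5-bis(methoxymethoxy)phenol
Product: 8 2-bromo-4-methoxy-3,5-bis(methoxymethoxy)phenol
Conditions: NBS (1.0 equiv), CH2Cl2, −78 → −20 °C
Reagents that add atoms: N-bromosuccinimide, O=C1CCC(=O)N1Br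
Why: Electrophilic aromatic bromination ortho to the free hydroxyl should give one monobromide because the two open ring positions are equivalent by symmetry and one equivalent of NBS is used at low temperature.

Step 6
Reactants: 8 2-bromo-4-methoxy-3,5-bis(methoxymethoxy)phenol; 3 N-methoxy-2-(methoxymethoxy)-N-methylacetamide
Product: 10 1-[2-hydroxy-5-methoxy-4,6-bis(methoxymethoxy)phenyl]-2-(methoxymethoxy)ethan-1-one, via dilithio phenolate 9 (not isolated)
Conditions: n-BuLi (2.2 equiv), THF, −78 °C; then 3, −78 → 0 °C; aq. NH4Cl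
Reagents that add atoms: none
Why: Deprotonation of the phenol and bromine–lithium exchange give an ortho-lithiated phenolate that should add once to the amide (Weinreb ketone synthesis), the chelated tetrahedral adduct blocking over-addition, so that the acyl group enters only at the former C–Br carbon, next to the free hydroxyl.

Step 7
Reactants: 10 1-[2-hydroxy-5-methoxy-4,6-bis(methoxymethoxy)phenyl]-2-(methoxymethoxy)ethan-1-one; 11 3-(trimethylsilyl)propiolic acid
Product: 13 1-[2-hydroxy-5-methoxy-4,6-bis(methoxymethoxy)phenyl]-2-(methoxymethoxy)-5-(trimethylsilyl)pent-4-yne-1,3-dione, via 3-(trimethylsilyl)propioloyl chloride 12 (not isolated)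
Conditions: 11, (COCl)2, cat. DMF, CH2Cl2, 0 °C → rt, concentrate; 10, LiN(SiMe3)2 (3.2 equiv), THF, −78 °C, then 12, −78 → −20 °C; AcOH
Reagents that add atoms: none
Why: Crossed Claisen-type C-acylation of the preformed ketone enolate (the one-pot variant of the Baker–Venkataraman route to 1,3-diketones) should take place at the acyl chloride carbon and not at the silyl-shielded alkyne terminus, the third equivalent of base holding the product as its diketonate until the acidic quench.

Step 8
Reactants: 13 1-[2-hydroxy-5-methoxy-4,6-bis(methoxymethoxy)phenyl]-2-(methoxymethoxy)-5-(trimethylsilyl)pent-4-yne-1,3-dione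
Product: 14 6-methoxy-3,5,7-tris(methoxymethoxy)-2-[(trimethylsilyl)ethynyl]-4H-chromen-4-one
Conditions: PPTS (0.2 equiv), 4 Å MS, PhMe, 70 °C
Reagents that add atoms: none
Why: Acid-catalysed cyclodehydration of an o-hydroxyaryl 1,3-diketone (classical chromone synthesis) should proceed by 6-exo-trig addition of the phenol to the electrophilic ynone carbonyl and loss of water, and a weak pyridinium acid in a dry aprotic medium should leave the MOM acetals in place.

Step 9
Reactants: 14 6-methoxy-3,5,7-tris(methoxymethoxy)-2-[(trimethylsilyl)ethynyl]-4H-chromen-4-one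
Product: 15 2-ethynyl-6-methoxy-3,5,7-tris(methoxymethoxy)-4H-chromen-4-one
Conditions: Bu4NF, AcOH, THF, −20 → 0 °C
Reagents that add atoms: none
Why: Fluoride-induced protodesilylation of the alkynylsilane, buffered with acetic acid so that no alkoxide or basic fluoride can add to the electrophilic enynone, should free the terminal alkyne.

Step 10
Reactants: 15 2-ethynyl-6-methoxy-3,5,7-tris(methoxymethoxy)-4H-chromen-4-one; 16 trans-1-methoxy-3-(trimethylsilyloxy)buta-1,3-diene
Product: 19 2-(4-hydroxyphenyl)-6-methoxy-3,5,7-tris(methoxymethoxy)-4H-chromen-4-one, via cyclohexa-1,4-diene cycloadduct 17 (not isolated), via 4'-O-trimethylsilyl ether 18 (not isolated)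
Conditions: 16 (4 equiv), PhMe, 120 °C, sealed tube; then K2CO3 (cat.), MeOH, rt
Reagents that add atoms: none
Why: The electron-rich diene should add across the terminal alkyne in a concerted but asynchronous normal-electron-demand (4+2) cycloaddition: the alkyne is conjugated through C2=C3 with C4=O, so its LUMO coefficient is largest at the terminal carbon, which bonds first to the nucleophilic CH2 terminus of the diene (C2'–C3'), and the methoxy-bearing terminus then closes onto the inner alkyne carbon (C1'–C6'). The closest known reaction type is the Diels–Alder reaction of 1-methoxy-3-silyloxybutadienes with ynones and propiolates, which gives 4-hydroxyaryl ketones and esters after loss of methanol. Ring B is closed by this intermolecular (4+2) annulation as the cyclohexa-1,4-diene 17, which should aromatise by 1,4-elimination of methanol (H from C3', OMe from C6') to silyl ether 18; catalytic K2CO3 in methanol then cleaves the aryl O–Si bond without touching the MOM acetals. No stereocentre survives: the methoxy-bearing C6' of 17 forms as a racemate and is erased on aromatisation. The step needs para regioselectivity and chemoselectivity for the alkyne; the first follows from the matched polarisation of the two partners, the second from the fact that C2=C3 is tetrasubstituted and donor-substituted and that C4=O is not activated without a Lewis acid. Because O3, O5 and O7 stay as MOM ethers, O4' should emerge as the only free hydroxyl.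

Step 11
Reactants: 19 2-(4-hydroxyphenyl)-6-methoxy-3,5,7-tris(methoxymethoxy)-4H-chromen-4-one; 20 1-bromo-3-methylbut-2-ene (prenyl bromide)
Product: 21 6-methoxy-3,5,7-tris(methoxymethoxy)-2-{4-[(3-methylbut-2-en-1-yl)oxy]phenyl}-4H-chromen-4-one
Conditions: K2CO3, acetone, 50 °C
Reagents that add atoms: none
Why: Williamson etherification (SN2 at the primary allylic carbon) should occur only at O4', the single free hydroxyl, since O3, O5 and O7 are blocked as MOM ethers.

Step 12
Reactants: 21 6-methoxy-3,5,7-tris(methoxymethoxy)-2-{4-[(3-methylbut-2-en-1-yl)oxy]phenyl}-4H-chromen-4-one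
Product: 22 3,5,7-trihydroxy-6-methoxy-2-{4-[(3-methylbut-2-en-1-yl)oxy]phenyl}-4H-chromen-4-one
Conditions: HCl (0.5 M), MeOH, 0 °C → rt
Reagents that add atoms: none
Why: Acid-catalysed transacetalisation with methanol (MOM cleavage via oxocarbenium ions, helped at O5 and O3 by the neighbouring carbonyl) should be much faster in dilute acid at or below room temperature than ionisation of the aryl prenyl ether, so the three hydroxyls are freed with the allyl ether intact.

Compound list
1 | methyl glycolate (methyl 2-hydroxyacetate) | COC(=O)CO | starting material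
2 | methyl 2-(methoxymethoxy)acetate | COCOCC(=O)OC | intermediate
3 | N-methoxy-2-(methoxymethoxy)-N-methylacetamide | COCOCC(=O)N(C)OC | intermediate
4 | 2-methoxyresorcinol (2-methoxybenzene-1,3-diol) | COc1c(O)cccc1O | starting material
5 | 2-methoxy-1,3-bis(methoxymethoxy)benzene | COCOc1cccc(OCOC)c1OC | intermediate
6 | 2-[4-methoxy-3,5-bis(methoxymethoxy)phenyl]-4,4,5,5-tetramethyl-1,3,2-dioxaborolane | COCOc1cc(B2OC(C)(C)C(C)(C)O2)cc(OCOC)c1OC | intermediate (not isolated)
7 | 4-methoxy-3,5-bis(methoxymethoxy)phenol | COCOc1cc(O)cc(OCOC)c1OC | intermediate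
8 | 2-bromo-4-methoxy-3,5-bis(methoxymethoxy)phenol | COCOc1cc(O)c(Br)c(OCOC)c1OC | intermediate
9 | lithium 2-lithio-4-methoxy-3,5-bis(methoxymethoxy)phenolate | COCOc1cc(O[Li])c([Li])c(OCOC)c1OC | intermediate (not isolated)
10 | 1-[2-hydroxy-5-methoxy-4,6-bis(methoxymethoxy)phenyl]-2-(methoxymethoxy)ethan-1-one | COCOCC(=O)c1c(O)cc(OCOC)c(OC)c1OCOC | intermediate
11 | 3-(trimethylsilyl)propiolic acid | C[Si](C)(C)C#CC(=O)O | starting material
12 | 3-(trimethylsilyl)propioloyl chloride | C[Si](C)(C)C#CC(=O)Cl | intermediate (not isolated)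
13 | 1-[2-hydroxy-5-methoxy-4,6-bis(methoxymethoxy)phenyl]-2-(methoxymethoxy)-5-(trimethylsilyl)pent-4-yne-1,3-dione (racemic; enolisable at C2) | COCOC(C(=O)C#C[Si](C)(C)C)C(=O)c1c(O)cc(OCOC)c(OC)c1OCOC | intermediate
14 | 6-methoxy-3,5,7-tris(methoxymethoxy)-2-[(trimethylsilyl)ethynyl]-4H-chromen-4-one | COCOc1c(C#C[Si](C)(C)C)oc2cc(OCOC)c(OC)c(OCOC)c2c1=O | intermediate
15 | 2-ethynyl-6-methoxy-3,5,7-tris(methoxymethoxy)-4H-chromen-4-one | COCOc1c(C#C)oc2cc(OCOC)c(OC)c(OCOC)c2c1=O | intermediate
16 | trans-1-methoxy-3-(trimethylsilyloxy)buta-1,3-diene | CO/C=C/C(=C)O[Si](C)(C)C | starting material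
17 | 6-methoxy-2-[6-methoxy-4-(trimethylsilyloxy)cyclohexa-1,4-dien-1-yl]-3,5,7-tris(methoxymethoxy)-4H-chromen-4-one (racemic) | COCOc1c(C2=CCC(O[Si](C)(C)C)=CC2OC)oc2cc(OCOC)c(OC)c(OCOC)c2c1=O | intermediate (not isolated)
18 | 6-methoxy-3,5,7-tris(methoxymethoxy)-2-[4-(trimethylsilyloxy)phenyl]-4H-chromen-4-one | COCOc1c(-c2ccc(O[Si](C)(C)C)cc2)oc2cc(OCOC)c(OC)c(OCOC)c2c1=O | intermediate (not isolated)
19 | 2-(4-hydroxyphenyl)-6-methoxy-3,5,7-tris(methoxymethoxy)-4H-chromen-4-one | COCOc1c(-c2ccc(O)cc2)oc2cc(OCOC)c(OC)c(OCOC)c2c1=O | intermediate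
20 | 1-bromo-3-methylbut-2-ene (prenyl bromide) | CC(C)=CCBr | starting material
21 | 6-methoxy-3,5,7-tris(methoxymethoxy)-2-{4-[(3-methylbut-2-en-1-yl)oxy]phenyl}-4H-chromen-4-one | COCOc1c(-c2ccc(OCC=C(C)C)cc2)oc2cc(OCOC)c(OC)c(OCOC)c2c1=O | intermediate
22 | 3,5,7-trihydroxy-6-methoxy-2-{4-[(3-methylbut-2-en-1-yl)oxy]phenyl}-4H-chromen-4-one (3,5,7-trihydroxy-6-methoxy-4'-prenyloxyflavone) | COc1c(O)cc2oc(-c3ccc(OCC=C(C)C)cc3)c(O)c(=O)c2c1O | target

Total step count: 12 (steps 1–2 make amide 3; steps 3–12 form the main line).
Longest linear sequence: 10 steps (from 4 to 22, steps 3–12).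

Steps most likely to fail

Step 10. The alkyne may be too weakly polarised by the electron-rich, threefold alkoxylated chromone, so that thermal decay of the diene outpaces cycloaddition, or addition may stop at an open-chain conjugate adduct that does not close. The fallback uses known chemistry, sets out from ketone 10 and returns at phenol 19, bringing ring B in as a ready-made benzoyl unit. Enolate acylation of 10 with 4-(benzyloxy)benzoyl chloride (LiN(SiMe3)2, THF, −78 °C → rt) should give 1-[4-(benzyloxy)phenyl]-3-[2-hydroxy-5-methoxy-4,6-bis(methoxymethoxy)phenyl]-2-(methoxymethoxy)propane-1,3-dione F1. Cyclodehydration under buffered acid (NaOAc, AcOH, 90 °C) should give 2-[4-(benzyloxy)phenyl]-6-methoxy-3,5,7-tris(methoxymethoxy)-4H-chromen-4-one F2. Hydrogenolysis (H2, Pd/C, EtOAc, rt) should then give 19.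

Step 8. Ring closure may take the wrong course, with the enol oxygen attacking the alkyne (6-endo-dig) to give a 4-pyranone, or the MOM group next to the ketone may be lost under the acid. The fallback sets out from ketone 10 and returns at silylalkyne 14; it closes the pyranone first and attaches the alkyne by cross-coupling. Condensation of 10 with N,N-dimethylformamide dimethyl acetal (PhMe, 80 °C) should give (Z)-3-(dimethylamino)-1-[2-hydroxy-5-methoxy-4,6-bis(methoxymethoxy)phenyl]-2-(methoxymethoxy)prop-2-en-1-one F3. On stirring with silica gel in CH2Cl2 this should close with loss of dimethylamine to 6-methoxy-3,5,7-tris(methoxymethoxy)-4H-chromen-4-one F4. Zincation at C2, directed by the ring oxygen and the neighbouring MOM ether, with TMPZnCl·LiCl (TMP = 2,2,6,6-tetramethylpiperidide; THF, rt) and quenching with I2 should give 2-iodo-6-methoxy-3,5,7-tris(methoxymethoxy)-4H-chromen-4-one F5. Sonogashira coupling with ethynyltrimethylsilane (PdCl2(PPh3)2, CuI, Et3N, THF, rt) should give 14.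

Step 12. The acid may ionise the allylic C–O bond of the prenyl ether, with loss of the prenyl group, before the slowest MOM ether (on O7) has gone. The fallback sets out from phenol 19 and returns at target 22; it builds the trisubstituted alkene only after all acid treatment. Alkylation of 19 with 2-bromo-1,1-diethoxyethane (Cs2CO3, DMF, 90 °C) should give 2-[4-(2,2-diethoxyethoxy)phenyl]-6-methoxy-3,5,7-tris(methoxymethoxy)-4H-chromen-4-one F6. Aqueous HCl in THF (50 °C) should remove the three MOM groups and the acetal together to give 2-[4-(3,5,7-trihydroxy-6-methoxy-4-oxo-4H-chromen-2-yl)phenoxy]acetaldehyde F7. Wittig olefination with excess isopropylidenetriphenylphosphorane (from isopropyltriphenylphosphonium iodide and n-BuLi, THF, −78 °C → rt; the excess is taken up by the three phenols) should give 22.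

Further compounds
F1 | step 10 | 1-[4-(benzyloxy)phenyl]-3-[2-hydroxy-5-methoxy-4,6-bis(methoxymethoxy)phenyl]-2-(methoxymethoxy)propane-1,3-dione (racemic) | COCOC(C(=O)c1ccc(OCc2ccccc2)cc1)C(=O)c1c(O)cc(OCOC)c(OC)c1OCOC
F2 | step 10 | 2-[4-(benzyloxy)phenyl]-6-methoxy-3,5,7-tris(methoxymethoxy)-4H-chromen-4-one | COCOc1c(-c2ccc(OCc3ccccc3)cc2)oc2cc(OCOC)c(OC)c(OCOC)c2c1=O
F3 | step 8 | (Z)-3-(dimethylamino)-1-[2-hydroxy-5-methoxy-4,6-bis(methoxymethoxy)phenyl]-2-(methoxymethoxy)prop-2-en-1-one | COCO/C(=C\N(C)C)C(=O)c1c(O)cc(OCOC)c(OC)c1OCOC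
F4 | step 8 | 6-methoxy-3,5,7-tris(methoxymethoxy)-4H-chromen-4-one | COCOc1coc2cc(OCOC)c(OC)c(OCOC)c2c1=O
F5 | step 8 | 2-iodo-6-methoxy-3,5,7-tris(methoxymethoxy)-4H-chromen-4-one | COCOc1c(I)oc2cc(OCOC)c(OC)c(OCOC)c2c1=O
F6 | step 12 | 2-[4-(2,2-diethoxyethoxy)phenyl]-6-methoxy-3,5,7-tris(methoxymethoxy)-4H-chromen-4-one | CCOC(COc1ccc(cc1)-c1oc2cc(OCOC)c(OC)c(OCOC)c2c(=O)c1OCOC)OCC
F7 | step 12 | 2-[4-(3,5,7-trihydroxy-6-methoxy-4-oxo-4H-chromen-2-yl)phenoxy]acetaldehyde | O=CCOc1ccc(cc1)-c1oc2cc(O)c(OC)c(O)c2c(=O)c1O
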